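**Strategy.** The cyclohexane is disconnected at the bond between the ring carbon that carries the acrylic acid and the acyloxy-bearing ring carbon. Read backwards, the homoallylic alcohol/α-methylene ester array C(OH)–CH–C(=CH2)CO2R is the signature of a γ-selective carbonyl allylation. The key step is therefore an intramolecular Nozaki–Hiyama allylation: divalent chromium reverses the polarity of a 2-(bromomethyl)enoate β-carbon, which attacks a tethered aldehyde, closes the six-membered ring, sets both new stereocentres and unveils the exocyclic methylene. The acyclic precursor takes its quaternary methyl/vinyl carbon and the neighbouring propenyl-bearing carbon from an enantioselective Ireland–Claisen rearrangement, and its silyloxy carbinol from a reagent-controlled ynone reduction.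

Key step: step 14

Assumption: the (4S,5S)-diazaborolidine of step 5 is taken to give the (2S,3R)-acid 10 by analogy with the usual facial preference of this controller; if the sense proves opposite, the (4R,5R)-reagent is used with nothing else changed.

Abbreviations: TBS = tert-butyldimethylsilyl, TBDPS = tert-butyldiphenylsilyl, TMSE = 2-(trimethylsilyl)ethyl, PMB = 4-methoxybenzyl; TBSO and TBDPSO denote the corresponding silyloxy groups.

Step 1
Reactants: 1 tert-butyl(but-3-yn-1-yloxy)dimethylsilane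
Product: 3 (2E)-5-(TBSO)-3-methylpent-2-en-1-ol, via alkenylalane 2 (not isolated)
Conditions: AlMe3 (2 equiv), Cp2ZrCl2 (0.25 equiv), CH2Cl2, 0 °C → rt; then n-BuLi, (CH2O)n, THF, −78 °C → rt; aq HCl work-up
Reagents that add atoms: trimethylaluminium C[Al](C)C; paraformaldehyde (as formaldehyde) C=O
Why: Zirconium-catalysed syn-carboalumination (Negishi carboalumination) should place methyl on the internal and aluminium on the terminal alkyne carbon, and hydroxymethylation of the derived alanate with retention fixes the E trisubstituted alkene.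

Step 2
Reactants: 3 (2E)-5-(TBSO)-3-methylpent-2-en-1-ol; 4 itaconic anhydride
Product: 5 4-{[(2E)-5-(TBSO)-3-methylpent-2-en-1-yl]oxy}-2-methylidene-4-oxobutanoic acid
Conditions: toluene, 70 °C
Reagents that add atoms: none
Why: Regioselective alcoholysis of the cyclic anhydride should occur at the more electrophilic, non-conjugated carbonyl and leave the acrylic acid free.

Step 3
Reactants: 5 the half ester
Product: 7 (2E)-5-(TBSO)-3-methylpent-2-en-1-yl 3-(hydroxymethyl)but-3-enoate, via mixed carbonic anhydride 6 (not isolated)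
Conditions: i-BuOCOCl, N-methylmorpholine, THF, −15 °C; then NaBH4, H2O, −15 → 0 °C; used crude at once
Reagents that add atoms: none
Why: Mixed-anhydride activation lets NaBH4 reduce only the activated carboxyl (mixed-anhydride reduction) while the allylic ester stays intact; immediate silylation forestalls lactonisation of the γ-hydroxy ester.

Step 4
Reactants: 7 the hydroxy ester
Product: 8 (2E)-5-(TBSO)-3-methylpent-2-en-1-yl 3-[(TBDPSO)methyl]but-3-enoate
Conditions: t-BuPh2SiCl, imidazole, DMF, 0 °C → rt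
Reagents that add atoms: tert-butyl(chloro)diphenylsilane CC(C)(C)[Si](Cl)(c1ccccc1)c1ccccc1
Why: Standard silylation of a primary alcohol; the TBDPS ether is chosen to survive the later selective cleavage of the primary TBS ether.

Step 5
Reactants: 8 the allylic but-3-enoate
Product: 10 (2S,3R)-5-(TBSO)-2-[3-(TBDPSO)prop-1-en-2-yl]-3-ethenyl-3-methylpentanoic acid, via boron enolate 9 (not isolated)
Conditions: (4S,5S)-2-bromo-1,3-bis{[3,5-bis(trifluoromethyl)phenyl]sulfonyl}-4,5-diphenyl-1,3,2-diazaborolidine (1.2 equiv), Et3N, toluene/hexane, −78 °C, then −20 → 4 °C; aqueous work-up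
Reagents that add atoms: none
Why: Enantioselective Ireland–Claisen rearrangement: the E(O) boron enolate (propenyl group trans to O–B) and the E trisubstituted allyl unit should pass through a chair that creates the quaternary carbon and its neighbour in one [3,3] shift with the methyl/propenyl relationship required in the ring, the diazaborolidine selecting the enantiomer.

Step 6
Reactants: 11 prop-2-ynoic acid; 12 2-(trimethylsilyl)ethanol
Product: 13 2-(trimethylsilyl)ethyl prop-2-ynoate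
Conditions: N,N′-dicyclohexylcarbodiimide, 4-(dimethylamino)pyridine (cat.), CH2Cl2, −20 → 0 °C
Reagents that add atoms: none
Why: Steglich esterification at low temperature installs the fluoride-labile ester that later masks the acrylic acid.

Step 7
Reactants: 10 the pentanoic acid; 13 2-(trimethylsilyl)ethyl prop-2-ynoate
Product: 16 TMSE (5S,6R)-8-(TBSO)-5-[3-(TBDPSO)prop-1-en-2-yl]-6-ethenyl-6-methyl-4-oxooct-2-ynoate, via acid chloride 14 (not isolated), via alkynylzinc bromide 15 (not isolated)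
Conditions: 10, 1-chloro-N,N,2-trimethylprop-1-en-1-amine, CH2Cl2, 0 °C; separately 13, lithium diisopropylamide, THF, −78 °C, then ZnBr2; combine, Pd(PPh3)4 (5 mol %), THF, 0 °C → rt
Reagents that add atoms: none
Why: Neutral chlorination by the α-chloroenamine followed by palladium-catalysed acylation of the alkynylzinc (Negishi acylation) should give the ynone without amine base, so the acidic α-stereocentre is not exposed to enolisation.

Step 8
Reactants: 16 the ynone
Product: 17 TMSE (4R,5S,6R)-8-(TBSO)-5-[3-(TBDPSO)prop-1-en-2-yl]-6-ethenyl-4-hydroxy-6-methyloct-2-ynoate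
Conditions: (R)-2-methyl-CBS-oxazaborolidine (1 equiv), catecholborane, toluene, −78 °C
Reagents that add atoms: none
Why: Corey–Bakshi–Shibata reduction, in which the catalyst distinguishes the small alkynyl from the branched alkyl side and should deliver hydride to give the 4R carbinol; on the assumption that the quaternary substituent is the large group, this is also the Felkin–Anh sense.

Step 9
Reactants: 17 the propargylic alcohol
Product: 18 TMSE (4R,5S,6R)-4,8-bis(TBSO)-5-[3-(TBDPSO)prop-1-en-2-yl]-6-ethenyl-6-methyloct-2-ynoate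
Conditions: t-BuMe2SiOSO2CF3, 2,6-lutidine, CH2Cl2, −78 → 0 °C
Reagents that add atoms: tert-butyldimethylsilyl trifluoromethanesulfonate CC(C)(C)[Si](C)(C)OS(=O)(=O)C(F)(F)F
Why: Silyl triflate silylation of a hindered secondary alcohol, which blocks lactonisation onto the ester in all later steps.

Step 10
Reactants: 18 the silyloxy ynoate
Product: 20 TMSE (2Z,4S,5S,6R)-4,8-bis(TBSO)-5-[3-(TBDPSO)prop-1-en-2-yl]-6-ethenyl-2-(hydroxymethyl)-6-methyloct-2-enoate, via α-alumino enoate 19 (not isolated)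
Conditions: i-Bu2AlH, N-methylmorpholine N-oxide, THF, 0 °C; then monomeric CH2O (cracked paraformaldehyde), −78 → 0 °C; Rochelle salt work-up
Reagents that add atoms: formaldehyde C=O
Why: Conjugate syn-hydroalumination of the ynoate (vinylalumination) and capture of the α-alumino enoate by formaldehyde at the α-carbon should place the ester cis and the hydroxymethyl group trans to the silyloxy-bearing chain.

Step 11
Reactants: 20 the allylic alcohol
Product: 21 TMSE (2E,4S,5S,6R)-2-(bromomethyl)-4,8-bis(TBSO)-5-[3-(TBDPSO)prop-1-en-2-yl]-6-ethenyl-6-methyloct-2-enoate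
Conditions: CBr4, PPh3, CH2Cl2, −20 → 0 °C
Reagents that add atoms: tetrabromomethane BrC(Br)(Br)Br
Why: Appel bromination of the primary allylic alcohol proceeds without allylic transposition and keeps the alkene geometry.

Step 12
Reactants: 21 the allylic bromide
Product: 22 TMSE (2E,4S,5S,6R)-2-(bromomethyl)-4-(TBSO)-5-[3-(TBDPSO)prop-1-en-2-yl]-6-ethenyl-8-hydroxy-6-methyloct-2-enoate
Conditions: camphorsulfonic acid (cat.), MeOH/CH2Cl2, 0 °C
Reagents that add atoms: none
Why: Acid-catalysed methanolysis should cleave the unhindered primary TBS ether much faster than the hindered secondary TBS ether or the TBDPS ether, and it avoids nucleophilic amines that would attack the allylic bromide.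

Step 13
Reactants: 22 the primary alcohol
Product: 23 TMSE (2E,4S,5S,6R)-2-(bromomethyl)-4-(TBSO)-5-[3-(TBDPSO)prop-1-en-2-yl]-6-ethenyl-6-methyl-8-oxooct-2-enoate
Conditions: Dess–Martin periodinane, CH2Cl2, 0 °C → rt
Reagents that add atoms: none
Why: Dess–Martin oxidation gives the aldehyde under neutral, amine-free conditions that the allylic bromide tolerates.

Step 14
Reactants: 23 the bromo aldehyde
Product: 25 TMSE 2-[(1R,2R,3S,4R,6S)-2-(TBSO)-3-[3-(TBDPSO)prop-1-en-2-yl]-4-ethenyl-6-hydroxy-4-methylcyclohexyl]prop-2-enoate, via allylchromium 24 (not isolated)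
Conditions: CrCl2 (6 equiv), THF, 0.01 M, rt
Reagents that add atoms: none
Why: Divalent chromium inserts into the allylic C–Br bond by two one-electron transfers to give the trivalent allylchromium 24, whose γ-carbon (the former enoate β-carbon) adds to the aldehyde with allylic transposition through a six-membered Zimmerman–Traxler chair, so two electrophilic carbons are joined by polarity reversal; the closest known reaction type is the intramolecular Nozaki–Hiyama allylation of ω-formyl 2-(bromomethyl)alk-2-enoates. The cyclohexane closes by 6-exo-trig attack on the aldehyde carbonyl (SE2′ at the allyl unit) through a trans-decalin-like bicyclic transition state. C-1 is controlled by the adjacent silyloxy stereocentre C-2: allylic 1,3-strain with the cis ester holds the C-2 hydrogen in the alkene plane, so the tethered aldehyde reaches the face that leaves the silyloxy and acrylate groups trans and equatorial. C-6 is controlled by the E geometry of the allyl unit fixed in step 10, which puts both ring-forming chains equatorial on the Zimmerman–Traxler chair and gives the 1,6-trans carbinol. The step needs γ- over α-attack and cyclisation over reductive 1,4-elimination or dimerisation; these are secured by the six-membered closure against an eight-membered alternative, the poor leaving ability of the silyl ether and high dilution. The competing chair, which would invert C-1, is disfavoured because it sets the silyloxy group and the ring methyl 1,3-diaxial.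

Step 15
Reactants: 26 3-methylfuran-2(5H)-one
Product: 29 PMB (2Z)-4-(acetyloxy)-2-methylbut-2-enoate, via sodium carboxylate 27 (not isolated), via hydroxy ester 28 (not isolated)
Conditions: NaOH (1.0 equiv), H2O/MeOH, rt, evaporate; 4-methoxybenzyl chloride, DMF, rt; then Ac2O, pyridine, 4-(dimethylamino)pyridine (cat.), 0 °C
Reagents that add atoms: sodium hydroxide [Na+].[OH-]; 4-methoxybenzyl chloride COc1ccc(CCl)cc1; acetic anhydride CC(=O)OC(C)=O
Why: Saponification of the butenolide delivers the Z geometry from the ring, and O-alkylation of the carboxylate followed at once by acetylation should trap the hydroxy ester before it can relactonise.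

Step 16
Reactants: 29 the PMB ester
Product: 30 (2Z)-4-(acetyloxy)-2-methylbut-2-enoic acid
Conditions: CF3CO2H, CH2Cl2, 0 °C
Reagents that add atoms: none
Why: Acidolysis of the PMB ester frees the acid without touching the acetate or the Z alkene.

Step 17
Reactants: 25 the cyclohexanol; 30 (2Z)-4-(acetyloxy)-2-methylbut-2-enoic acid
Product: 32 TMSE 2-[(1R,2R,3S,4R,6S)-6-{[(2Z)-4-(acetyloxy)-2-methylbut-2-enoyl]oxy}-2-(TBSO)-3-[3-(TBDPSO)prop-1-en-2-yl]-4-ethenyl-4-methylcyclohexyl]prop-2-enoate, via mixed anhydride 31 (not isolated)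
Conditions: 30, 2,4,6-trichlorobenzoyl chloride, Et3N, toluene, rt; then 25, 4-(dimethylamino)pyridine, toluene, rt
Reagents that add atoms: none
Why: Yamaguchi esterification acylates the equatorial secondary alcohol with retention and is the established way to transfer Z-2-methylbut-2-enoyl groups without isomerisation to the E isomer.

Step 18
Reactants: 32 the fully protected ester
Product: 33 2-[(1S,2R,3S,4R,6S)-6-{[(2Z)-4-(acetyloxy)-2-methylbut-2-enoyl]oxy}-4-ethenyl-2-hydroxy-3-(3-hydroxyprop-1-en-2-yl)-4-methylcyclohexyl]prop-2-enoic acid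
Conditions: Bu4NF, AcOH (1:1), THF, 0 °C → rt; then pH 4 phosphate buffer, cold extraction
Reagents that add atoms: none
Why: Fluoride-induced fragmentation of the TMSE ester and desilylation of the three silyl ethers; the unhindered ester should fall first, so the hindered C-2 hydroxyl is released only when the carboxyl is a carboxylate that cannot lactonise, and the buffered medium spares the acetate and the enoate.

**Compound list**

1 | tert-butyl(but-3-yn-1-yloxy)dimethylsilane | C#CCCO[Si](C)(C)C(C)(C)C | starting material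
2 | (E)-[4-(TBSO)-2-methylbut-1-en-1-yl]dimethylalumane | C[Al](C)/C=C(\C)CCO[Si](C)(C)C(C)(C)C | intermediate
3 | (2E)-5-(TBSO)-3-methylpent-2-en-1-ol | OC/C=C(\C)CCO[Si](C)(C)C(C)(C)C | intermediate
4 | itaconic anhydride (3-methylideneoxolane-2,5-dione) | C=C1CC(=O)OC1=O | starting material
5 | 4-{[(2E)-5-(TBSO)-3-methylpent-2-en-1-yl]oxy}-2-methylidene-4-oxobutanoic acid | OC(=O)C(=C)CC(=O)OC/C=C(\C)CCO[Si](C)(C)C(C)(C)C | intermediate
6 | isobutyl carbonic mixed anhydride of 5 | CC(C)COC(=O)OC(=O)C(=C)CC(=O)OC/C=C(\C)CCO[Si](C)(C)C(C)(C)C | intermediate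
7 | (2E)-5-(TBSO)-3-methylpent-2-en-1-yl 3-(hydroxymethyl)but-3-enoate | OCC(=C)CC(=O)OC/C=C(\C)CCO[Si](C)(C)C(C)(C)C | intermediate
8 | (2E)-5-(TBSO)-3-methylpent-2-en-1-yl 3-[(TBDPSO)methyl]but-3-enoate | CC(C)(C)[Si](c1ccccc1)(c1ccccc1)OCC(=C)CC(=O)OC/C=C(\C)CCO[Si](C)(C)C(C)(C)C | intermediate
9 | E(O) boron ketene acetal of 8 carrying the (4S,5S)-1,3-bis{[3,5-bis(trifluoromethyl)phenyl]sulfonyl}-4,5-diphenyl-1,3,2-diazaborolidin-2-yl group on oxygen | CC(C)(C)[Si](c1ccccc1)(c1ccccc1)OCC(=C)/C=C(/OB1N(S(=O)(=O)c2cc(cc(c2)C(F)(F)F)C(F)(F)F)[C@@H](c2ccccc2)[C@H](c2ccccc2)N1S(=O)(=O)c1cc(cc(c1)C(F)(F)F)C(F)(F)F)OC/C=C(\C)CCO[Si](C)(C)C(C)(C)C | intermediate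
10 | (2S,3R)-5-(TBSO)-2-[3-(TBDPSO)prop-1-en-2-yl]-3-ethenyl-3-methylpentanoic acid | C=C[C@@](C)(CCO[Si](C)(C)C(C)(C)C)[C@@H](C(=C)CO[Si](c1ccccc1)(c1ccccc1)C(C)(C)C)C(=O)O | intermediate
11 | prop-2-ynoic acid | C#CC(=O)O | starting material
12 | 2-(trimethylsilyl)ethanol | C[Si](C)(C)CCO | starting material
13 | 2-(trimethylsilyl)ethyl prop-2-ynoate | C#CC(=O)OCC[Si](C)(C)C | intermediate
14 | (2S,3R)-5-(TBSO)-2-[3-(TBDPSO)prop-1-en-2-yl]-3-ethenyl-3-methylpentanoyl chloride | C=C[C@@](C)(CCO[Si](C)(C)C(C)(C)C)[C@@H](C(=C)CO[Si](c1ccccc1)(c1ccccc1)C(C)(C)C)C(=O)Cl | intermediate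
15 | bromo{3-oxo-3-[2-(trimethylsilyl)ethoxy]prop-1-yn-1-yl}zinc | Br[Zn]C#CC(=O)OCC[Si](C)(C)C | intermediate
16 | TMSE (5S,6R)-8-(TBSO)-5-[3-(TBDPSO)prop-1-en-2-yl]-6-ethenyl-6-methyl-4-oxooct-2-ynoate | C=C[C@@](C)(CCO[Si](C)(C)C(C)(C)C)[C@@H](C(=C)CO[Si](c1ccccc1)(c1ccccc1)C(C)(C)C)C(=O)C#CC(=O)OCC[Si](C)(C)C | intermediate
17 | TMSE (4R,5S,6R)-8-(TBSO)-5-[3-(TBDPSO)prop-1-en-2-yl]-6-ethenyl-4-hydroxy-6-methyloct-2-ynoate | C=C[C@@](C)(CCO[Si](C)(C)C(C)(C)C)[C@@H](C(=C)CO[Si](c1ccccc1)(c1ccccc1)C(C)(C)C)[C@@H](O)C#CC(=O)OCC[Si](C)(C)C | intermediate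
18 | TMSE (4R,5S,6R)-4,8-bis(TBSO)-5-[3-(TBDPSO)prop-1-en-2-yl]-6-ethenyl-6-methyloct-2-ynoate | C=C[C@@](C)(CCO[Si](C)(C)C(C)(C)C)[C@@H](C(=C)CO[Si](c1ccccc1)(c1ccccc1)C(C)(C)C)[C@@H](O[Si](C)(C)C(C)(C)C)C#CC(=O)OCC[Si](C)(C)C | intermediate
19 | α-(diisobutylalumino) enoate from syn-hydroalumination of 18 (aluminium trans, ester cis to the silyloxy-bearing chain) | C=C[C@@](C)(CCO[Si](C)(C)C(C)(C)C)[C@@H](C(=C)CO[Si](c1ccccc1)(c1ccccc1)C(C)(C)C)[C@@H](O[Si](C)(C)C(C)(C)C)/C=C(/[Al](CC(C)C)CC(C)C)C(=O)OCC[Si](C)(C)C | intermediate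
20 | TMSE (2Z,4S,5S,6R)-4,8-bis(TBSO)-5-[3-(TBDPSO)prop-1-en-2-yl]-6-ethenyl-2-(hydroxymethyl)-6-methyloct-2-enoate | C=C[C@@](C)(CCO[Si](C)(C)C(C)(C)C)[C@@H](C(=C)CO[Si](c1ccccc1)(c1ccccc1)C(C)(C)C)[C@@H](O[Si](C)(C)C(C)(C)C)/C=C(/CO)C(=O)OCC[Si](C)(C)C | intermediate
21 | TMSE (2E,4S,5S,6R)-2-(bromomethyl)-4,8-bis(TBSO)-5-[3-(TBDPSO)prop-1-en-2-yl]-6-ethenyl-6-methyloct-2-enoate | C=C[C@@](C)(CCO[Si](C)(C)C(C)(C)C)[C@@H](C(=C)CO[Si](c1ccccc1)(c1ccccc1)C(C)(C)C)[C@@H](O[Si](C)(C)C(C)(C)C)/C=C(/CBr)C(=O)OCC[Si](C)(C)C | intermediate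
22 | TMSE (2E,4S,5S,6R)-2-(bromomethyl)-4-(TBSO)-5-[3-(TBDPSO)prop-1-en-2-yl]-6-ethenyl-8-hydroxy-6-methyloct-2-enoate | C=C[C@@](C)(CCO)[C@@H](C(=C)CO[Si](c1ccccc1)(c1ccccc1)C(C)(C)C)[C@@H](O[Si](C)(C)C(C)(C)C)/C=C(/CBr)C(=O)OCC[Si](C)(C)C | intermediate
23 | TMSE (2E,4S,5S,6R)-2-(bromomethyl)-4-(TBSO)-5-[3-(TBDPSO)prop-1-en-2-yl]-6-ethenyl-6-methyl-8-oxooct-2-enoate | C=C[C@@](C)(CC=O)[C@@H](C(=C)CO[Si](c1ccccc1)(c1ccccc1)C(C)(C)C)[C@@H](O[Si](C)(C)C(C)(C)C)/C=C(/CBr)C(=O)OCC[Si](C)(C)C | intermediate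
24 | dichloro(allyl)chromium derived from 23 (chromium on the former bromomethyl carbon) | C=C[C@@](C)(CC=O)[C@@H](C(=C)CO[Si](c1ccccc1)(c1ccccc1)C(C)(C)C)[C@@H](O[Si](C)(C)C(C)(C)C)/C=C(/C[Cr](Cl)Cl)C(=O)OCC[Si](C)(C)C | intermediate
25 | TMSE 2-[(1R,2R,3S,4R,6S)-2-(TBSO)-3-[3-(TBDPSO)prop-1-en-2-yl]-4-ethenyl-6-hydroxy-4-methylcyclohexyl]prop-2-enoate | C=C[C@@]1(C)C[C@H](O)[C@@H](C(=C)C(=O)OCC[Si](C)(C)C)[C@H](O[Si](C)(C)C(C)(C)C)[C@@H]1C(=C)CO[Si](c1ccccc1)(c1ccccc1)C(C)(C)C | intermediate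
26 | 3-methylfuran-2(5H)-one | CC1=CCOC1=O | starting material
27 | sodium (2Z)-4-hydroxy-2-methylbut-2-enoate | C/C(=C/CO)C(=O)[O-].[Na+] | intermediate
28 | PMB (2Z)-4-hydroxy-2-methylbut-2-enoate | C/C(=C/CO)C(=O)OCc1ccc(OC)cc1 | intermediate
29 | PMB (2Z)-4-(acetyloxy)-2-methylbut-2-enoate | C/C(=C/COC(C)=O)C(=O)OCc1ccc(OC)cc1 | intermediate
30 | (2Z)-4-(acetyloxy)-2-methylbut-2-enoic acid | C/C(=C/COC(C)=O)C(=O)O | intermediate
31 | (2Z)-4-(acetyloxy)-2-methylbut-2-enoic 2,4,6-trichlorobenzoic anhydride | C/C(=C/COC(C)=O)C(=O)OC(=O)c1c(Cl)cc(Cl)cc1Cl | intermediate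
32 | TMSE 2-[(1R,2R,3S,4R,6S)-6-{[(2Z)-4-(acetyloxy)-2-methylbut-2-enoyl]oxy}-2-(TBSO)-3-[3-(TBDPSO)prop-1-en-2-yl]-4-ethenyl-4-methylcyclohexyl]prop-2-enoate | C=C[C@@]1(C)C[C@H](OC(=O)/C(C)=C\COC(C)=O)[C@@H](C(=C)C(=O)OCC[Si](C)(C)C)[C@H](O[Si](C)(C)C(C)(C)C)[C@@H]1C(=C)CO[Si](c1ccccc1)(c1ccccc1)C(C)(C)C | intermediate
33 | 2-[(1S,2R,3S,4R,6S)-6-{[(2Z)-4-(acetyloxy)-2-methylbut-2-enoyl]oxy}-4-ethenyl-2-hydroxy-3-(3-hydroxyprop-1-en-2-yl)-4-methylcyclohexyl]prop-2-enoic acid | C=C[C@@]1(C)C[C@H](OC(=O)/C(C)=C\COC(C)=O)[C@@H](C(=C)C(=O)O)[C@H](O)[C@@H]1C(=C)CO | target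

**Step count.** Total: 18 steps. Longest linear sequence: 15 steps (steps 1–5, 7–14, 17 and 18, from compound 1).

**Steps most likely to fail**

Step 14 (key step). What may go wrong: E/Z equilibration of the allylchromium before addition, which would divert the closure through the cis-fused transition state to the epimeric carbinol and its lactonisation, or reductive 1,4-elimination of the silyloxy group. The fallback replaces the organochromium closure by a radical one. It sets out from compound 20, which is acetylated (Ac2O, pyridine) to the allylic acetate F1. Selective methanolysis of the primary TBS ether (camphorsulfonic acid, MeOH) should give the primary alcohol F2, and Dess–Martin oxidation the aldehyde F3. SmI2 in THF/t-BuOH at −78 °C should then generate the ketyl radical, which adds 6-exo to the enoate β-carbon through a chair with the oxygen and the ester-bearing carbon trans; the samarium enolate formed on further reduction expels acetate and unveils the methylene group. The sequence comes back to the route at compound 25.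

Step 7. What may go wrong: ketene formation from the acid chloride with loss of the α-stereocentre, or decomposition of the electrophilic 4-oxo-2-ynoate during the coupling. The fallback adds the alkyne to an aldehyde and then oxidises. From compound 10, LiAlH4 reduction gives the primary alcohol F4 and Dess–Martin oxidation the aldehyde F5. Addition of lithiated 13 (LiN(SiMe3)2, THF, −78 °C) gives the propargylic alcohol F6 as a mixture of carbinol epimers, and a second Dess–Martin oxidation converges both epimers on compound 16.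

Step 10. What may go wrong: 1,2-reduction of the ester in competition with conjugate hydroalumination, or protonation of the aluminium allenolate instead of capture by formaldehyde. The fallback uses hydrostannation and cross-coupling. From compound 18, Pd(PPh3)4-catalysed syn-hydrostannation with Bu3SnH gives the α-stannyl enoate F7, and iododestannylation (I2, CH2Cl2, 0 °C) gives the α-iodo enoate F8 with retention. Stille coupling with (tributylstannyl)methanol (Pd(PPh3)4, dioxane, 80 °C) returns compound 20.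

**Further compounds**

F1 | step 14 | TMSE (2Z,4S,5S,6R)-2-[(acetyloxy)methyl]-4,8-bis(TBSO)-5-[3-(TBDPSO)prop-1-en-2-yl]-6-ethenyl-6-methyloct-2-enoate | C=C[C@@](C)(CCO[Si](C)(C)C(C)(C)C)[C@@H](C(=C)CO[Si](c1ccccc1)(c1ccccc1)C(C)(C)C)[C@@H](O[Si](C)(C)C(C)(C)C)/C=C(/COC(C)=O)C(=O)OCC[Si](C)(C)C
F2 | step 14 | TMSE (2Z,4S,5S,6R)-2-[(acetyloxy)methyl]-4-(TBSO)-5-[3-(TBDPSO)prop-1-en-2-yl]-6-ethenyl-8-hydroxy-6-methyloct-2-enoate | C=C[C@@](C)(CCO)[C@@H](C(=C)CO[Si](c1ccccc1)(c1ccccc1)C(C)(C)C)[C@@H](O[Si](C)(C)C(C)(C)C)/C=C(/COC(C)=O)C(=O)OCC[Si](C)(C)C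
F3 | step 14 | TMSE (2Z,4S,5S,6R)-2-[(acetyloxy)methyl]-4-(TBSO)-5-[3-(TBDPSO)prop-1-en-2-yl]-6-ethenyl-6-methyl-8-oxooct-2-enoate | C=C[C@@](C)(CC=O)[C@@H](C(=C)CO[Si](c1ccccc1)(c1ccccc1)C(C)(C)C)[C@@H](O[Si](C)(C)C(C)(C)C)/C=C(/COC(C)=O)C(=O)OCC[Si](C)(C)C
F4 | step 7 | (2S,3R)-5-(TBSO)-2-[3-(TBDPSO)prop-1-en-2-yl]-3-ethenyl-3-methylpentan-1-ol | C=C[C@@](C)(CCO[Si](C)(C)C(C)(C)C)[C@@H](C(=C)CO[Si](c1ccccc1)(c1ccccc1)C(C)(C)C)CO
F5 | step 7 | (2S,3R)-5-(TBSO)-2-[3-(TBDPSO)prop-1-en-2-yl]-3-ethenyl-3-methylpentanal | C=C[C@@](C)(CCO[Si](C)(C)C(C)(C)C)[C@@H](C(=C)CO[Si](c1ccccc1)(c1ccccc1)C(C)(C)C)C=O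
F6 | step 7 | TMSE (4RS,5S,6R)-8-(TBSO)-5-[3-(TBDPSO)prop-1-en-2-yl]-6-ethenyl-4-hydroxy-6-methyloct-2-ynoate (both C-4 epimers) | C=C[C@@](C)(CCO[Si](C)(C)C(C)(C)C)[C@@H](C(=C)CO[Si](c1ccccc1)(c1ccccc1)C(C)(C)C)C(O)C#CC(=O)OCC[Si](C)(C)C
F7 | step 10 | TMSE (2E,4R,5S,6R)-4,8-bis(TBSO)-5-[3-(TBDPSO)prop-1-en-2-yl]-6-ethenyl-6-methyl-2-(tributylstannyl)oct-2-enoate | C=C[C@@](C)(CCO[Si](C)(C)C(C)(C)C)[C@@H](C(=C)CO[Si](c1ccccc1)(c1ccccc1)C(C)(C)C)[C@@H](O[Si](C)(C)C(C)(C)C)/C=C(/[Sn](CCCC)(CCCC)CCCC)C(=O)OCC[Si](C)(C)C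
F8 | step 10 | TMSE (2E,4R,5S,6R)-4,8-bis(TBSO)-5-[3-(TBDPSO)prop-1-en-2-yl]-6-ethenyl-2-iodo-6-methyloct-2-enoate | C=C[C@@](C)(CCO[Si](C)(C)C(C)(C)C)[C@@H](C(=C)CO[Si](c1ccccc1)(c1ccccc1)C(C)(C)C)[C@@H](O[Si](C)(C)C(C)(C)C)/C=C(/I)C(=O)OCC[Si](C)(C)C
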